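**Plan**

1. Atom numbers follow the chroman-2-one core. The lactone is cut at O1–C2 and C3–C4 (C2–C3 come from Meldrum's acid), leading back through an ortho-hydroxybenzhydrol to a 2-hydroxybenzophenone.
2. Ring A is then cut at C5–C6 and C4a–C8a. Its oxygens at C7 and C8a are 1,3-related and the adjacent C4a and C5 carry the carbonyl and the styryl group, which is the pattern a 1,1,3-trioxygenated butadiene gives on adding to an aroyl styryl alkyne.
3. The enynone is cut at the carbonyl–alkyne bond into an enyne unit from coniferaldehyde (one-carbon homologation) and vanillin.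
4. Forward: the enynone chain is assembled, ring A is built by cycloaddition–aromatisation, the ketone is reduced, the lactone ring is closed by quinone methide annulation, and the silyl groups are removed.
5. The E alkene is carried over from coniferaldehyde. The only stereocenter, C4 (R), is set by a chiral phosphoric acid when Meldrum's acid adds to the ortho-quinone methide.

Key step: step 8

Remarks: Ar = 4-(tert-butyldimethylsilyloxy)-3-methoxyphenyl throughout. (R)-TRIP = (R)-3,3'-bis(2,4,6-triisopropylphenyl)-1,1'-binaphthyl-2,2'-diyl hydrogen phosphate. Assumption: (R)-TRIP is taken to give the 4R product. The quinone methide of step 11 carries a second ortho substituent, so this sense of induction would have to be confirmed; (S)-TRIP would be used in the same way if it is reversed.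

**Route**

Step 1
Reactants: 1 coniferaldehyde
Product: 2 (E)-3-Ar-prop-2-enal
Conditions: TBSCl, imidazole, DMF, rt
Reagents that add atoms: tert-butyldimethylsilyl chloride (TBSCl), CC(C)(C)[Si](C)(C)Cl
Why: Imidazole-mediated O-silylation of a phenol (silyl ether protection) is routine, leaves the enal untouched and masks the acidic OH for the organolithium step.

Step 2
Reactants: 2 (E)-3-Ar-prop-2-enal
Product: 3 tert-butyl{4-[(1E)-4,4-dibromobuta-1,3-dien-1-yl]-2-methoxyphenoxy}dimethylsilane
Conditions: CBr4, PPh3, CH2Cl2, 0 °C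
Reagents that add atoms: carbon tetrabromide, BrC(Br)(Br)Br
Why: Corey–Fuchs dibromo-olefination (Wittig reaction of the dibromomethylene ylide formed in the flask) is standard for enals and does not touch the E-styryl double bond.

Step 3
Reactants: 4 vanillin
Product: 5 4-(tert-butyldimethylsilyloxy)-3-methoxybenzaldehyde
Conditions: TBSCl, imidazole, DMF, rt
Reagents that add atoms: tert-butyldimethylsilyl chloride (TBSCl), CC(C)(C)[Si](C)(C)Cl
Why: The same phenol silylation as in step 1 gives the aldehyde partner in a form that tolerates a lithium acetylide.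

Step 4
Reactants: 3 dibromodiene; 5 silylated vanillin
Product: 7 racemic (4E)-1,5-bis-Ar-pent-4-en-2-yn-1-ol, via lithium enynide 6 (not isolated)
Conditions: n-BuLi (2.1 equiv), THF, −78 °C; then 5, −78 → 0 °C; H2O
Reagents that add atoms: none
Why: In the second stage of the Corey–Fuchs sequence, bromine–lithium exchange and Fritsch–Buttenberg–Wiechell rearrangement give acetylide 6, which adds 1,2 to aldehyde 5; the carbinol centre forms racemic and is removed by oxidation in step 5.

Step 5
Reactants: 7 propargylic alcohol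
Product: 8 (4E)-1,5-bis-Ar-pent-4-en-2-yn-1-one
Conditions: MnO2, CH2Cl2, rt
Reagents that add atoms: none
Why: MnO2 oxidation of an alcohol that is both benzylic and propargylic is a mild route to ynones and should spare the aryl silyl ethers and the enyne.

Step 6
Reactants: 9 methyl acetoacetate
Product: 10 methyl 3-(trimethylsilyloxy)but-2-enoate (E/Z mixture, geometry immaterial)
Conditions: TMSCl, Et3N, hexane, rt
Reagents that add atoms: trimethylsilyl chloride (TMSCl), C[Si](C)(C)Cl
Why: Silyl enol ether formation from the enolisable β-keto ester with TMSCl and Et3N is the standard first stage of bis-silyl diene preparation.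

Step 7
Reactants: 10 silyl enol ether
Product: 12 1-methoxy-1,3-bis(trimethylsilyloxy)buta-1,3-diene, via lithium dienolate 11 (not isolated)
Conditions: LiN(i-Pr)2 (LDA), THF, −78 °C; then TMSCl, −78 °C → rt
Reagents that add atoms: trimethylsilyl chloride (TMSCl), C[Si](C)(C)Cl
Why: Kinetic γ-deprotonation of 10 by LDA and O-silylation of the ester dienolate 11 is the usual second stage of this diene synthesis; the ketene acetal geometry is irrelevant because that carbon becomes aromatic.

Step 8
Reactants: 8 enynone; 12 bis-silyl diene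
Product: 15 {2,4-dihydroxy-6-[(E)-2-Ar-ethenyl]phenyl}(Ar)methanone, via cyclohexadiene adduct 13 (not isolated), via bis-trimethylsilyl ether 14 (not isolated)
Conditions: 12 (2.5 equiv), PhMe, 80 °C, sealed tube; then 1 M HCl, THF, 0 °C
Reagents that add atoms: none
Why: The electron-rich CH2 terminus of diene 12 bonds to the alkyne carbon β to the ketone of 8 (future C5) while the ketene acetal carbon bonds to the α carbon (future C4a) in a thermal, strongly asynchronous [4+2] cycloaddition (at the limit a Mukaiyama–Michael addition followed by collapse of the allenolate onto the silyloxy-stabilised cation), giving cyclohexa-1,4-diene 13. 1,4-Elimination of methanol from the mixed ketal carbon aromatises 13 to bis-silyl ether 14, and brief dilute acid cleaves the two aryl O–SiMe3 bonds but not the aryl tert-butyldimethylsilyl ethers, giving 15. The closest known reaction type is the cycloaddition–aromatisation of 1,1,3-trioxygenated butadienes with alkynoates and alkynones to give resorcinol derivatives. Ring A is closed by intermolecular [4+2] cycloaddition that forms C5–C6 and C4a–C8a, and no stereocenter is created. The step needs regioselectivity, secured by the matched polarisation of the donor diene and the acceptor ynone (oxygens end at C8a ortho to the ketone and at C7), and chemoselectivity, secured because the alkyne is the only π bond directly conjugated to the carbonyl and because the absence of a Lewis acid keeps the silyl groups on the diene and disfavours attack at the ketone carbon.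

Step 9
Reactants: 15 dihydroxybenzophenone
Product: 16 {4-(tert-butyldimethylsilyloxy)-2-hydroxy-6-[(E)-2-Ar-ethenyl]phenyl}(Ar)methanone
Conditions: TBSCl (1.05 equiv), imidazole, CH2Cl2, 0 °C
Reagents that add atoms: tert-butyldimethylsilyl chloride (TBSCl), CC(C)(C)[Si](C)(C)Cl
Why: In this regioselective phenol silylation the C8a hydroxyl is hydrogen-bonded to and shielded by the ketone, so one equivalent of TBSCl should silylate only the free, more acidic C7 hydroxyl, which blocks para-quinone methide formation in step 11.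

Step 10
Reactants: 16 hydroxybenzophenone
Product: 17 racemic 5-(tert-butyldimethylsilyloxy)-2-[Ar(hydroxy)methyl]-3-[(E)-2-Ar-ethenyl]phenol
Conditions: NaBH4, THF/EtOH, 0 °C; used without chromatography
Reagents that add atoms: none
Why: Borohydride reduction of an ortho-hydroxybenzophenone to the ortho-hydroxybenzhydrol is standard, and the racemic carbinol centre does not matter because it becomes planar in the quinone methide of step 11.

Step 11
Reactants: 17 ortho-hydroxybenzhydrol; 18 Meldrum's acid
Product: 22 (4R)-7-(tert-butyldimethylsilyloxy)-4-Ar-5-[(E)-2-Ar-ethenyl]chroman-2-one, via ortho-quinone methide 19 (not isolated), via Meldrum's acid adduct 20 (not isolated), via lactone acid 21 (not isolated)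
Conditions: 18 (1.5 equiv), (R)-TRIP (10 mol %), PhMe, rt; then 90 °C
Reagents that add atoms: none
Why: The phosphoric acid dehydrates 17 to quinone methide 19 and, hydrogen-bonded to its carbonyl and to the enol of Meldrum's acid, directs conjugate addition to one face of the methide carbon (C4 set as R under catalyst control), after which the phenol opens the acylal with loss of acetone and acid 21 decarboxylates on heating, i.e. a chiral Brønsted acid-catalysed 1,3-dicarbonyl addition to an in situ ortho-quinone methide followed by Meldrum's acid lactonisation–decarboxylation.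

Step 12
Reactants: 22 tris-silyl lactone
Product: 23 (4R)-7-hydroxy-4-(4-hydroxy-3-methoxyphenyl)-5-[(E)-2-(4-hydroxy-3-methoxyphenyl)ethenyl]chroman-2-one
Conditions: Bu4NF/AcOH (1:1, 3.5 equiv), THF, 0 °C
Reagents that add atoms: none
Why: Fluoride-mediated cleavage of the three aryl silyl ethers is fast at 0 °C, acetic acid buffering keeps the medium non-basic so the aryl lactone should stay closed, and C4 has neither a leaving group nor an acidic hydrogen and cannot epimerise.

**Compound list**

1 | coniferaldehyde, (E)-3-(4-hydroxy-3-methoxyphenyl)prop-2-enal | COc1cc(/C=C/C=O)ccc1O | starting material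
2 | (E)-3-[4-(tert-butyldimethylsilyloxy)-3-methoxyphenyl]prop-2-enal | COc1cc(/C=C/C=O)ccc1O[Si](C)(C)C(C)(C)C | intermediate
3 | tert-butyl{4-[(1E)-4,4-dibromobuta-1,3-dien-1-yl]-2-methoxyphenoxy}dimethylsilane | COc1cc(/C=C/C=C(Br)Br)ccc1O[Si](C)(C)C(C)(C)C | intermediate
4 | vanillin | COc1cc(C=O)ccc1O | starting material
5 | 4-(tert-butyldimethylsilyloxy)-3-methoxybenzaldehyde | COc1cc(C=O)ccc1O[Si](C)(C)C(C)(C)C | intermediate
6 | lithium (E)-4-Ar-but-3-en-1-yn-1-ide (not isolated) | COc1cc(/C=C/C#C[Li])ccc1O[Si](C)(C)C(C)(C)C | intermediate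
7 | racemic (4E)-1,5-bis-Ar-pent-4-en-2-yn-1-ol | COc1cc(/C=C/C#CC(O)c2ccc(O[Si](C)(C)C(C)(C)C)c(OC)c2)ccc1O[Si](C)(C)C(C)(C)C | intermediate
8 | (4E)-1,5-bis-Ar-pent-4-en-2-yn-1-one | COc1cc(/C=C/C#CC(=O)c2ccc(O[Si](C)(C)C(C)(C)C)c(OC)c2)ccc1O[Si](C)(C)C(C)(C)C | intermediate
9 | methyl acetoacetate | COC(=O)CC(C)=O | starting material
10 | methyl 3-(trimethylsilyloxy)but-2-enoate (E/Z mixture) | COC(=O)C=C(C)O[Si](C)(C)C | intermediate
11 | lithium dienolate of 10 (not isolated) | COC(O[Li])=CC(=C)O[Si](C)(C)C | intermediate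
12 | 1-methoxy-1,3-bis(trimethylsilyloxy)buta-1,3-diene | COC(O[Si](C)(C)C)=CC(=C)O[Si](C)(C)C | intermediate
13 | racemic cyclohexa-1,4-diene adduct: (6-methoxy-4,6-bis(trimethylsilyloxy)-2-[(E)-2-Ar-ethenyl]cyclohexa-1,4-dien-1-yl)(Ar)methanone (not isolated) | COC1(O[Si](C)(C)C)C=C(O[Si](C)(C)C)CC(/C=C/c2ccc(O[Si](C)(C)C(C)(C)C)c(OC)c2)=C1C(=O)c3ccc(O[Si](C)(C)C(C)(C)C)c(OC)c3 | intermediate
14 | bis(trimethylsilyl) ether of 15 (not isolated) | COc1cc(/C=C/c2cc(O[Si](C)(C)C)cc(O[Si](C)(C)C)c2C(=O)c3ccc(O[Si](C)(C)C(C)(C)C)c(OC)c3)ccc1O[Si](C)(C)C(C)(C)C | intermediate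
15 | {2,4-dihydroxy-6-[(E)-2-Ar-ethenyl]phenyl}(Ar)methanone | COc1cc(/C=C/c2cc(O)cc(O)c2C(=O)c3ccc(O[Si](C)(C)C(C)(C)C)c(OC)c3)ccc1O[Si](C)(C)C(C)(C)C | intermediate
16 | {4-(tert-butyldimethylsilyloxy)-2-hydroxy-6-[(E)-2-Ar-ethenyl]phenyl}(Ar)methanone | COc1cc(/C=C/c2cc(O[Si](C)(C)C(C)(C)C)cc(O)c2C(=O)c3ccc(O[Si](C)(C)C(C)(C)C)c(OC)c3)ccc1O[Si](C)(C)C(C)(C)C | intermediate
17 | racemic 5-(tert-butyldimethylsilyloxy)-2-[Ar(hydroxy)methyl]-3-[(E)-2-Ar-ethenyl]phenol | COc1cc(/C=C/c2cc(O[Si](C)(C)C(C)(C)C)cc(O)c2C(O)c3ccc(O[Si](C)(C)C(C)(C)C)c(OC)c3)ccc1O[Si](C)(C)C(C)(C)C | intermediate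
18 | Meldrum's acid, 2,2-dimethyl-1,3-dioxane-4,6-dione | CC1(C)OC(=O)CC(=O)O1 | starting material
19 | ortho-quinone methide: 3-(tert-butyldimethylsilyloxy)-6-(Ar-methylidene)-5-[(E)-2-Ar-ethenyl]cyclohexa-2,4-dien-1-one, exocyclic geometry undefined (not isolated) | COc1cc(/C=C/C2=CC(O[Si](C)(C)C(C)(C)C)=CC(=O)C2=Cc3ccc(O[Si](C)(C)C(C)(C)C)c(OC)c3)ccc1O[Si](C)(C)C(C)(C)C | intermediate
20 | 5-[(R)-Ar{4-(tert-butyldimethylsilyloxy)-2-hydroxy-6-[(E)-2-Ar-ethenyl]phenyl}methyl]-2,2-dimethyl-1,3-dioxane-4,6-dione (not isolated) | COc1cc(/C=C/c2cc(O[Si](C)(C)C(C)(C)C)cc(O)c2[C@@H](c3ccc(O[Si](C)(C)C(C)(C)C)c(OC)c3)C4C(=O)OC(C)(C)OC4=O)ccc1O[Si](C)(C)C(C)(C)C | intermediate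
21 | (4R)-7-(tert-butyldimethylsilyloxy)-4-Ar-5-[(E)-2-Ar-ethenyl]-2-oxochroman-3-carboxylic acid, C3 epimers (not isolated) | COc1cc(/C=C/c2cc(O[Si](C)(C)C(C)(C)C)cc3c2[C@@H](c4ccc(O[Si](C)(C)C(C)(C)C)c(OC)c4)C(C(=O)O)C(=O)O3)ccc1O[Si](C)(C)C(C)(C)C | intermediate
22 | (4R)-7-(tert-butyldimethylsilyloxy)-4-Ar-5-[(E)-2-Ar-ethenyl]chroman-2-one | COc1cc(/C=C/c2cc(O[Si](C)(C)C(C)(C)C)cc3c2[C@@H](c4ccc(O[Si](C)(C)C(C)(C)C)c(OC)c4)CC(=O)O3)ccc1O[Si](C)(C)C(C)(C)C | intermediate
23 | (4R)-7-hydroxy-4-(4-hydroxy-3-methoxyphenyl)-5-[(E)-2-(4-hydroxy-3-methoxyphenyl)ethenyl]chroman-2-one (CNP0277187.1) | COc1cc(/C=C/c2cc(O)cc3c2[C@@H](c2ccc(O)c(OC)c2)CC(=O)O3)ccc1O | target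

**Step count and risks**

Total steps: 12. Longest linear sequence: 9 steps (1 → 2 → 3 → 7 → 8 → 15 → 16 → 17 → 22 → 23; steps 1, 2, 4, 5, 8, 9, 10, 11, 12).

Steps most likely to fail:

Step 8. The aroyl alkyne is deactivated by the para-silyloxy donor and is flanked by two bulky groups, so cycloaddition may be slower than thermal breakdown of the diene. The diene terminus may also attack the ketone carbon, which would lead to a [3+3] salicylate instead of the benzophenone.

Fallback: it sets out from 3 and comes back at 17. Lithium enynide 6, made from 3 as in step 4, is quenched with DMF to give (E)-5-Ar-pent-4-en-2-ynal F1, a smaller and more electrophilic dienophile. Heating F1 with diene 12 in toluene should give, through cyclohexadiene adduct F2 and bis-trimethylsilyl ether F3 and after dilute HCl, 2,4-dihydroxy-6-[(E)-2-Ar-ethenyl]benzaldehyde F4. TBSCl and imidazole silylate its non-chelated 4-hydroxyl to give salicylaldehyde silyl ether F5. Separately, commercial 4-bromo-2-methoxyphenol is silylated to aryl bromide F6 and converted with Mg in THF into Grignard reagent F7. Addition of F7 (2.2 equiv, the first consumed by the phenol) to F5 at 0 °C gives benzhydrol 17. The aryl group is thus attached after ring A is built, and the ketone stage and steps 9 and 10 are bypassed.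

Step 11. Facial control may be poor because the styryl group ortho to the methide twists the quinone methide away from the geometry the catalyst pocket expects. Meldrum's acid, itself a fairly strong acid, may also trigger a racemic background addition. Reversible C–C bond formation during the heating phase could erode the enantiomeric purity further.

Fallback: it sets out from 17 and comes back at 22. Benzhydrol 17 is treated with sodium p-toluenesulfinate and a catalytic acid in CH2Cl2 to give 2-[Ar(tosyl)methyl]phenol sulfone F8. Under biphasic aqueous NaHCO3/toluene with a cinchona-derived bifunctional squaramide (quinine- or quinidine-based, whichever gives 4R), base releases quinone methide 19 at low concentration and Meldrum's acid 18 adds as its catalyst-bound enolate to give 20. Warming the organic phase with catalytic TsOH then closes it through 21 to 22. No Brønsted acid is present during the C–C bond formation, which removes the background pathway.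

Step 10. Reduction may overshoot: under the basic borohydride conditions the electron-rich benzhydrol can eliminate to the quinone methide, which is reduced further to the diarylmethane. The benzhydrol may also ionise and oligomerise on isolation.

Fallback: it sets out from 16 and comes back at 22. Ketone 16 is heated with ethyl (triphenylphosphoranylidene)acetate in toluene; Wittig olefination gives ethyl 3,3-diarylacrylate F9, which lactonises in the flask to 4-arylcoumarin F10. Copper hydride-catalysed asymmetric conjugate reduction (Cu(OAc)2, DTBM-SEGPHOS in the enantiomeric form that delivers hydride to the face giving 4R, diethoxymethylsilane, t-BuOH, toluene) then gives 22 directly. The benzhydrol and the quinone methide are avoided, and the stilbene, not being conjugated to a carbonyl, should survive.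

**Further compounds**

F1 | step 8 | (E)-5-[4-(tert-butyldimethylsilyloxy)-3-methoxyphenyl]pent-4-en-2-ynal | COc1cc(/C=C/C#CC=O)ccc1O[Si](C)(C)C(C)(C)C
F2 | step 8 | cyclohexa-1,4-diene adduct of F1 and 12: 6-methoxy-4,6-bis(trimethylsilyloxy)-2-[(E)-2-Ar-ethenyl]cyclohexa-1,4-diene-1-carbaldehyde | COC1(O[Si](C)(C)C)C=C(O[Si](C)(C)C)CC(/C=C/c2ccc(O[Si](C)(C)C(C)(C)C)c(OC)c2)=C1C=O
F3 | step 8 | 2,4-bis(trimethylsilyloxy)-6-[(E)-2-Ar-ethenyl]benzaldehyde | COc1cc(/C=C/c2cc(O[Si](C)(C)C)cc(O[Si](C)(C)C)c2C=O)ccc1O[Si](C)(C)C(C)(C)C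
F4 | step 8 | 2,4-dihydroxy-6-[(E)-2-Ar-ethenyl]benzaldehyde | COc1cc(/C=C/c2cc(O)cc(O)c2C=O)ccc1O[Si](C)(C)C(C)(C)C
F5 | step 8 | 4-(tert-butyldimethylsilyloxy)-2-hydroxy-6-[(E)-2-Ar-ethenyl]benzaldehyde | COc1cc(/C=C/c2cc(O[Si](C)(C)C(C)(C)C)cc(O)c2C=O)ccc1O[Si](C)(C)C(C)(C)C
F6 | step 8 | (4-bromo-2-methoxyphenoxy)(tert-butyl)dimethylsilane | COc1cc(Br)ccc1O[Si](C)(C)C(C)(C)C
F7 | step 8 | [4-(tert-butyldimethylsilyloxy)-3-methoxyphenyl]magnesium bromide | COc1cc([Mg]Br)ccc1O[Si](C)(C)C(C)(C)C
F8 | step 11 | racemic 5-(tert-butyldimethylsilyloxy)-2-[Ar(4-methylbenzenesulfonyl)methyl]-3-[(E)-2-Ar-ethenyl]phenol | COc1cc(/C=C/c2cc(O[Si](C)(C)C(C)(C)C)cc(O)c2C(c3ccc(O[Si](C)(C)C(C)(C)C)c(OC)c3)S(=O)(=O)c4ccc(C)cc4)ccc1O[Si](C)(C)C(C)(C)C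
F9 | step 10 | ethyl 3-Ar-3-{4-(tert-butyldimethylsilyloxy)-2-hydroxy-6-[(E)-2-Ar-ethenyl]phenyl}prop-2-enoate (acrylate geometry undefined) | CCOC(=O)C=C(c1ccc(O[Si](C)(C)C(C)(C)C)c(OC)c1)c1c(O)cc(O[Si](C)(C)C(C)(C)C)cc1/C=C/c1ccc(O[Si](C)(C)C(C)(C)C)c(OC)c1
F10 | step 10 | 7-(tert-butyldimethylsilyloxy)-4-Ar-5-[(E)-2-Ar-ethenyl]chromen-2-one | COc1cc(/C=C/c2cc(O[Si](C)(C)C(C)(C)C)cc3oc(=O)cc(-c4ccc(O[Si](C)(C)C(C)(C)C)c(OC)c4)c23)ccc1O[Si](C)(C)C(C)(C)C
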